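- Grey, the simulated run nearest this flask, has the same initiator but 1.4 equiv of solid reagent against the flask's 1.00 equiv. It levels off near 63.0 % starting material by 8.00 d. Amber, with 2.2 equiv, levels off near 63.2 %, so going from grey's charge to amber's carries the run no further, and I put grey's end down to the initiator dying.

| flask | starting material | solid reagent | initiator | remark | time |
|---|---|---|---|---|---|
| grey | 0.50 M | 1.4 equiv | 3.9 mol% | run made earlier |  |
| amber | 0.50 M | 2.2 equiv | 3.9 mol% | run made earlier |  |
| violet | 0.50 M | 1 equiv | 7.8 mol% | run made earlier |  |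
| flask | 0.50 M | 1.00 equiv | 3.9 mol% |  | 15 d |

| run | time / d | starting material / % | product / % |
|---|---|---|---|
| grey | 0.625 | 90.8 | 4.8 |
| grey | 1.67 | 79.3 | 14.6 |
| grey | 3.00 | 71.2 | 22.1 |
| grey | 5.00 | 65.6 | 26.6 |
| grey | 8.00 | 63.0 | 28.7 |
| grey | 10.0 | 63.3 | 29.2 |
| grey | 12.0 | 63.8 | 29.2 |
| amber | 1.04 | 84.9 | 9.3 |
| amber | 1.67 | 78.7 | 13.8 |
| amber | 2.00 | 76.2 | 16.5 |
| amber | 3.00 | 70.2 | 20.9 |
| amber | 5.00 | 65.9 | 26.8 |
| amber | 8.00 | 63.2 | 30.2 |
| amber | 12.0 | 63.8 | 29.5 |
| violet | 2.50 | 61.4 | 23.4 |
| violet | 5.00 | 50.6 | 33.1 |
| violet | 8.00 | 50.4 | 33.8 |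
| violet | 10.0 | 50.3 | 34.1 |
| violet | 12.0 | 50.2 | 34.9 |

(standard deviation of a reading: 0.5 percentage points)

- as a solid, counted per litre of solution: solid reagent
- at the start none of the solid reagent is in solution

- how much of the starting material has reacted by 15 d
- how much product there is at 15 d, in percent of the starting material charged
- amount of product if the flask were left three thousand times as long, in percent of the starting material charged

- Violet has 1 equiv of solid reagent and twice the flask's initiator, and it stands still from about 5.00 d: 50.6 % starting material then, 50.2 % at 12.0 d. I read this as the solid reagent, here the limiting reagent, coming to its end. None is in solution at the start, so I let it enter at its own pace: 1.00 equiv should last about as long in the flask, and grey's charge about 7.00 d.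
- So the flask should follow grey until about 5.00 d and then stop, while grey goes on. My first answer is grey's loss at that time, 34.4 %.
- Going round again, grey and amber read 65.6 % and 65.9 % at 5.00 d, so I take violet's different solid charge as harmless up to that time. Violet's loss over grey's at 5.00 d is 1.44, close to the root of the loading ratio, 1.41. My rule, for 0.50 M starting material and 1.00 equiv of solid reagent, is therefore that flasks stop together, with losses as the root of their initiator loadings. Violet's final loss, 49.7 %, then gives the flask's stopping conversion, 35.1 %, which is less than grey's 37.0 %.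
- Grey's product share at 5.00 d turns that into 27.2 % product. I hold this for the long run too, taking violet's gain of 1.1 percentage points between 8.00 d and 12.0 d for scatter.
- The forecast gives 36.4 % reacted, 30 % product and 35.5 % in the long run, reasoning “so the flask behaves like grey”.
- The flask gives 35.3 % reacted against my 35.1 %, 27.5 % product at 15 d, and 27.5 % in the long run.

    initiator → 2 initiating radical (k = 0.0450 h⁻¹)
    starting material + initiating radical ⇌ chain carrier (K = 4900 M⁻¹, k = 4.50 × 10⁵ M⁻¹ h⁻¹)
    partner + chain carrier → product + initiating radical (k = 7.10 × 10⁵ M⁻¹ h⁻¹)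
    2 chain carrier → ended chains (k = 1.20 × 10⁶ M⁻¹ s⁻¹)
    partner → decomposed reagent (k = 0.210 h⁻¹)
    solid reagent ⇌ partner, rate k6*(cs6 - [partner]) while solid is left; crystals form when [partner] > cs6 (solubility = 0.0880 M, k = 0.0490 h⁻¹)

- The neighbouring flask has the same solid reagent but 6.6 mol% of initiator, so the rule scales the stopping conversion by the root of the loadings: 35.1 % becomes 45.7 %. That neighbour gives 45.9 % reacted and 32.7 % product. At 15.0 d its solid reagent stands at 0 % and its starting material at 54.1 %.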